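**Retrosynthetic overview**

1. Acid 22 comes from methyl ester 21. The acetate arm at C3 is put on last, by Lewis-acid displacement at the peroxyketal carbon of methoxydioxolane 19 with the ring intact.
2. Key disconnection: both C–O bonds of the 1,2-dioxolane (the only ring). C5–OO is made by catalytic asymmetric conjugate hydroperoxidation of (E)-enone 16 with H2O2; C3–O follows by peroxyhemiketal closure to 18.
3. Enone 16 comes from terminal alkyne 14 (carboalumination/acylation); 14 comes from ester 12 (reduction/homologation).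
4. Ester 12 comes from a B-alkyl Suzuki coupling of alkene 10 with dienyl iodide 7. 10 comes from a Cu-catalysed conjugate addition to methyl crotonate (side-chain stereocentre); 7 comes from cinnamyl bromide and a silylpropyne.
5. Ring order: one ring only, formed in step 7.

Assumption: the facial sense of the two catalyst-controlled steps (ligand in step 3, cinchona amine in step 7) is taken by analogy with the parent reactions; if either proves opposite, the antipodal ligand or the quinidine-derived pseudo-enantiomer is used with nothing else changed.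

**Route**

Step 1
Reactants: 1 1-(trimethylsilyl)propyne; 2 (E)-cinnamyl bromide
Product: 5 [(1E)-hex-1-en-5-yn-1-yl]benzene, via lithiated silylpropyne 3 (not isolated), via silyl enyne 4 (not isolated)
Conditions: n-BuLi, THF, −78 °C; then 2, −78 °C → rt; then K2CO3 (cat.), MeOH, rt
Reagents that add atoms: none
Why: Propargylic lithiation and SN2 alkylation by the primary allylic bromide, then protodesilylation of the alkynylsilane, leave the E-styrene untouched.

Step 2
Reactants: 5 [(1E)-hex-1-en-5-yn-1-yl]benzene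
Product: 7 [(1E,5E)-6-iodohexa-1,5-dien-1-yl]benzene, via alkenylzirconocene 6 (not isolated)
Conditions: Cp2Zr(H)Cl, THF, rt; then I2, 0 °C
Reagents that add atoms: iodine, II
Why: Schwartz hydrozirconation adds syn to the terminal alkyne (faster than to the internal styrene) and iodinolysis proceeds with retention, giving the E-iodoalkene.

Step 3
Reactants: 8 methyl (E)-but-2-enoate; 9 but-3-en-1-ylmagnesium bromide
Product: 10 methyl (3R)-3-methylhept-6-enoate
Conditions: CuBr·SMe2 (5 mol %), (S,R)-Josiphos (6 mol %), t-BuOMe, −75 °C; aq NH4Cl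
Reagents that add atoms: none
Why: Copper-catalysed asymmetric conjugate addition of a Grignard reagent to a crotonate; the ligand directs the butenyl group to the Si face of C3, which sets the side-chain stereocentre as R.

Step 4
Reactants: 10 methyl (3R)-3-methylhept-6-enoate; 7 [(1E,5E)-6-iodohexa-1,5-dien-1-yl]benzene
Product: 12 methyl (3R,8E,12E)-3-methyl-13-phenyltrideca-8,12-dienoate, via alkylborane 11 (not isolated)
Conditions: 9-BBN, THF, rt; then 7, PdCl2(dppf) (5 mol %), AsPh3, Cs2CO3, DMF/H2O, rt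
Reagents that add atoms: none
Why: Anti-Markovnikov hydroboration of the terminal alkene followed by B-alkyl Suzuki–Miyaura coupling, which keeps the E geometry of the iodoalkene and does not touch the ester or the stereocentre.

Step 5
Reactants: 12 methyl (3R,8E,12E)-3-methyl-13-phenyltrideca-8,12-dienoate
Product: 14 [(1E,5E,11R)-11-methyltetradeca-1,5-dien-13-yn-1-yl]benzene, via aldehyde 13 (not isolated)
Conditions: DIBAL-H, CH2Cl2, −78 °C; then MeOH, K2CO3, dimethyl (1-diazo-2-oxopropyl)phosphonate, → rt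
Reagents that add atoms: dimethyl (1-diazo-2-oxopropyl)phosphonate, CC(=O)C(=[N+]=[N-])P(=O)(OC)OC
Why: Partial ester reduction and in-situ Seyferth–Gilbert homologation (Bestmann–Ohira reagent); the stereocentre is β to the aldehyde and cannot epimerise.

Step 6
Reactants: 14 [(1E,5E,11R)-11-methyltetradeca-1,5-dien-13-yn-1-yl]benzene
Product: 16 (3E,6R,11E,15E)-4,6-dimethyl-16-phenylhexadeca-3,11,15-trien-2-one, via alkenylalane 15 (not isolated)
Conditions: Me3Al, Cp2ZrCl2 (20 mol %), CH2Cl2, 0 °C → rt; excess Me3Al removed in vacuo; then AcCl, Pd(PPh3)4 (5 mol %), THF, 0 °C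
Reagents that add atoms: trimethylaluminium, C[Al](C)C; acetyl chloride, CC(Cl)=O
Why: Negishi zirconium-catalysed syn-carboalumination puts methyl on the internal carbon, and Pd-catalysed acylation with retention gives the E-enone (methyl cis to acetyl); the internal alkenes are inert.

Step 7
Reactants: 16 (3E,6R,11E,15E)-4,6-dimethyl-16-phenylhexadeca-3,11,15-trien-2-one
Product: 18 (5R)-3,5-dimethyl-5-[(2R,7E,11E)-2-methyl-12-phenyldodeca-7,11-dien-1-yl]-1,2-dioxolan-3-ol (both C3 epimers), via hydroperoxy ketone 17 (not isolated)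
Conditions: 9-amino-9-deoxy-epi-quinine (10 mol %), TFA (20 mol %), 50 % aq H2O2 (3 equiv), dioxane, 35 °C
Reagents that add atoms: hydrogen peroxide, OO
Why: Proposed new method: the primary amine condenses with the methyl ketone to an iminium ion whose protonated quinuclidine hydrogen-bonds H2O2 and delivers it to the Re face of the β-carbon (C4); because the E geometry fixes where methyl and alkyl sit, face selection alone sets the tertiary C–OO centre as R (ring C5), and hydroperoxy ketone 17 released on hydrolysis closes to the peroxyhemiketal faster than it can give epoxide; the closest known reaction type is the cinchona primary-amine (iminium) catalysed hydroperoxidation of β-monosubstituted acyclic enones to peroxyhemiketals and epoxidation of 3-substituted cyclic enones, not yet shown for an acyclic β,β-disubstituted enone.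

Step 8
Reactants: 18 (5R)-3,5-dimethyl-5-[(2R,7E,11E)-2-methyl-12-phenyldodeca-7,11-dien-1-yl]-1,2-dioxolan-3-ol
Product: 19 (5R)-3-methoxy-3,5-dimethyl-5-[(2R,7E,11E)-2-methyl-12-phenyldodeca-7,11-dien-1-yl]-1,2-dioxolane (both C3 epimers)
Conditions: MeOH, PPTS (cat.), rt
Reagents that add atoms: methanol, CO
Why: Acid-catalysed ketalisation of the peroxyhemiketal exchanges only the anomeric C3 substituent; C5 is not involved and both C3 epimers converge in the next step.

Step 9
Reactants: 19 (5R)-3-methoxy-3,5-dimethyl-5-[(2R,7E,11E)-2-methyl-12-phenyldodeca-7,11-dien-1-yl]-1,2-dioxolane; 20 tert-butyl[(1-methoxyethenyl)oxy]dimethylsilane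
Product: 21 methyl 2-[(3S,5R)-3,5-dimethyl-5-[(2R,7E,11E)-2-methyl-12-phenyldodeca-7,11-dien-1-yl]-1,2-dioxolan-3-yl]acetate
Conditions: 20 (2 equiv), TMSOTf (0.2 equiv), CH2Cl2, −78 °C
Reagents that add atoms: none
Why: TMSOTf ionises the peroxyketal to the dioxolan-3-yl cation and the silyl ketene acetal adds anti to the larger C5 substituent, a Mukaiyama-type displacement known for 3-alkoxy-1,2-dioxolanes; this gives (3S) with only a modest preference, so the C3 epimer is removed by chromatography.

Step 10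
Reactants: 21 methyl 2-[(3S,5R)-3,5-dimethyl-5-[(2R,7E,11E)-2-methyl-12-phenyldodeca-7,11-dien-1-yl]-1,2-dioxolan-3-yl]acetate
Product: 22 2-[(3S,5R)-3,5-dimethyl-5-[(2R,7E,11E)-2-methyl-12-phenyldodeca-7,11-dien-1-yl]-1,2-dioxolan-3-yl]acetic acid
Conditions: LiOH, THF/H2O, 0 °C → rt; then 1 M HCl to pH 3
Reagents that add atoms: lithium hydroxide, [Li+].[OH-]
Why: Saponification; the fully substituted dialkyl peroxide has no α-hydrogen for base-induced fragmentation and the carboxylate does not undergo retro-Michael opening.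

**Compound list**

1 | 1-(trimethylsilyl)propyne | CC#C[Si](C)(C)C | starting material
2 | (E)-cinnamyl bromide | BrC/C=C/c1ccccc1 | starting material
3 | [3-(trimethylsilyl)prop-2-yn-1-yl]lithium | [Li]CC#C[Si](C)(C)C | intermediate
4 | trimethyl[(5E)-6-phenylhex-5-en-1-yn-1-yl]silane | C[Si](C)(C)C#CCC/C=C/c1ccccc1 | intermediate
5 | [(1E)-hex-1-en-5-yn-1-yl]benzene | C#CCC/C=C/c1ccccc1 | intermediate
6 | chloridobis(cyclopentadienyl)[(1E,5E)-6-phenylhexa-1,5-dien-1-yl]zirconium | Cl[Zr](/C=C/CC/C=C/c1ccccc1)(C1C=CC=C1)C1C=CC=C1 | intermediate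
7 | [(1E,5E)-6-iodohexa-1,5-dien-1-yl]benzene | I/C=C/CC/C=C/c1ccccc1 | intermediate
8 | methyl (E)-but-2-enoate | C/C=C/C(=O)OC | starting material
9 | but-3-en-1-ylmagnesium bromide | C=CCC[Mg]Br | starting material
10 | methyl (3R)-3-methylhept-6-enoate | C[C@H](CCC=C)CC(=O)OC | intermediate
11 | methyl (3R)-7-(9-borabicyclo[3.3.1]nonan-9-yl)-3-methylheptanoate | C[C@H](CCCCB1C2CCCC1CCC2)CC(=O)OC | intermediate
12 | methyl (3R,8E,12E)-3-methyl-13-phenyltrideca-8,12-dienoate | C[C@H](CCCC/C=C/CC/C=C/c1ccccc1)CC(=O)OC | intermediate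
13 | (3R,8E,12E)-3-methyl-13-phenyltrideca-8,12-dienal | C[C@H](CCCC/C=C/CC/C=C/c1ccccc1)CC=O | intermediate
14 | [(1E,5E,11R)-11-methyltetradeca-1,5-dien-13-yn-1-yl]benzene | C[C@H](CCCC/C=C/CC/C=C/c1ccccc1)CC#C | intermediate
15 | dimethyl[(1E,4R,9E,13E)-2,4-dimethyl-14-phenyltetradeca-1,9,13-trien-1-yl]alumane | C[C@H](CCCC/C=C/CC/C=C/c1ccccc1)C/C(C)=C/[Al](C)C | intermediate
16 | (3E,6R,11E,15E)-4,6-dimethyl-16-phenylhexadeca-3,11,15-trien-2-one | C[C@H](CCCC/C=C/CC/C=C/c1ccccc1)C/C(C)=C/C(C)=O | intermediate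
17 | (4R,6R,11E,15E)-4-hydroperoxy-4,6-dimethyl-16-phenylhexadeca-11,15-dien-2-one | C[C@H](CCCC/C=C/CC/C=C/c1ccccc1)C[C@@](C)(OO)CC(C)=O | intermediate
18 | (5R)-3,5-dimethyl-5-[(2R,7E,11E)-2-methyl-12-phenyldodeca-7,11-dien-1-yl]-1,2-dioxolan-3-ol (both C3 epimers) | C[C@H](CCCC/C=C/CC/C=C/c1ccccc1)C[C@]1(C)CC(C)(O)OO1 | intermediate
19 | (5R)-3-methoxy-3,5-dimethyl-5-[(2R,7E,11E)-2-methyl-12-phenyldodeca-7,11-dien-1-yl]-1,2-dioxolane (both C3 epimers) | C[C@H](CCCC/C=C/CC/C=C/c1ccccc1)C[C@]1(C)CC(C)(OC)OO1 | intermediate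
20 | tert-butyl[(1-methoxyethenyl)oxy]dimethylsilane | COC(=C)O[Si](C)(C)C(C)(C)C | starting material
21 | methyl 2-[(3S,5R)-3,5-dimethyl-5-[(2R,7E,11E)-2-methyl-12-phenyldodeca-7,11-dien-1-yl]-1,2-dioxolan-3-yl]acetate | C[C@H](CCCC/C=C/CC/C=C/c1ccccc1)C[C@]1(C)C[C@@](C)(CC(=O)OC)OO1 | intermediate
22 | 2-[(3S,5R)-3,5-dimethyl-5-[(2R,7E,11E)-2-methyl-12-phenyldodeca-7,11-dien-1-yl]-1,2-dioxolan-3-yl]acetic acid | C[C@H](CCCC/C=C/CC/C=C/c1ccccc1)C[C@]1(C)C[C@@](C)(CC(=O)O)OO1 | target

**Step count**

Total: 10 steps. Longest linear sequence: 9 steps (steps 1, 2 and 4–10, from 1-(trimethylsilyl)propyne and cinnamyl bromide through iodide 7). The branch from methyl crotonate (steps 3–10) is 8 steps.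

**Three steps most likely to fail**

Step 7 (the proposed new step). The hindered β,β-disubstituted enone may form the iminium slowly. E/Z scrambling through the dienamine would erode the facial fidelity at C5, and enamine-driven epoxide closure competes. The fallback uses known chemistry; it sets out from 14 and comes back at 18. Carboalumination of 14 as in step 6 and trapping of 15 with paraformaldehyde gives the primary allylic alcohol F1. Sharpless asymmetric epoxidation (Ti(OiPr)4, L-(+)-DET, t-BuOOH) gives the (2S,3S)-epoxy alcohol F2. Dess–Martin oxidation gives the epoxy aldehyde F3, and MeMgBr gives the secondary epoxy alcohol F4 (carbinol epimers, irrelevant later). Red-Al opens the epoxide at the carbinol-adjacent carbon to the 1,3-diol F5. Selective tosylation of the secondary hydroxyl gives the monotosylate F6, and KOtBu closes the oxetane F7 through the tertiary alkoxide. Ethereal H2O2 with TMSOTf opens the oxetane at the tertiary carbon with inversion to the hydroperoxy alcohol F8. Dess–Martin oxidation of the secondary alcohol then gives 17, which closes to 18.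

Step 9. The two C5 substituents (methyl and 2-methylalkyl) differ little in size, so the facial bias at the C3 cation is weak and the diastereomer ratio may be low. The fallback sets out from 18 and comes back at 21, and replaces the C–C displacement by a C–O ring closure. Wittig olefination of the open keto form with Ph3P=CHCO2Me (PhCO2H cat., toluene, 60 °C) gives the hydroperoxy enoate F9. Et2NH in CF3CH2OH then closes the dioxolane by 5-exo peroxy-Michael addition. This closure is reversible, so the C3 epimers equilibrate and the unwanted one can be resubjected after separation.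

Step 6. Direct acylation of the alkenylalane can be low-yielding (methyl transfer from residual Me3Al, over-addition to the ketone). The fallback sets out from 14 and comes back at 16. Carboalumination as in step 6 and iodinolysis of 15 gives the vinyl iodide F10. Stille coupling with tributyl(1-ethoxyvinyl)stannane (Pd(PPh3)4, CuI, DMF) gives the dienol ether F11, and 1 M HCl in THF releases enone 16.

Further compounds
F1 | step 7 | (2E,5R,10E,14E)-3,5-dimethyl-15-phenylpentadeca-2,10,14-trien-1-ol | C[C@H](CCCC/C=C/CC/C=C/c1ccccc1)C/C(C)=C/CO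
F2 | step 7 | [(2S,3S)-3-methyl-3-[(2R,7E,11E)-2-methyl-12-phenyldodeca-7,11-dien-1-yl]oxiran-2-yl]methanol | C[C@H](CCCC/C=C/CC/C=C/c1ccccc1)C[C@]1(C)O[C@H]1CO
F3 | step 7 | (2R,3S)-3-methyl-3-[(2R,7E,11E)-2-methyl-12-phenyldodeca-7,11-dien-1-yl]oxirane-2-carbaldehyde | C[C@H](CCCC/C=C/CC/C=C/c1ccccc1)C[C@]1(C)O[C@H]1C=O
F4 | step 7 | 1-[(2S,3S)-3-methyl-3-[(2R,7E,11E)-2-methyl-12-phenyldodeca-7,11-dien-1-yl]oxiran-2-yl]ethan-1-ol (carbinol epimers) | C[C@H](CCCC/C=C/CC/C=C/c1ccccc1)C[C@]1(C)O[C@H]1C(C)O
F5 | step 7 | (4S,6R,11E,15E)-4,6-dimethyl-16-phenylhexadeca-11,15-diene-2,4-diol (C2 epimers) | C[C@H](CCCC/C=C/CC/C=C/c1ccccc1)C[C@](C)(O)CC(C)O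
F6 | step 7 | (4S,6R,11E,15E)-4-hydroxy-4,6-dimethyl-16-phenylhexadeca-11,15-dien-2-yl 4-methylbenzenesulfonate (C2 epimers) | C[C@H](CCCC/C=C/CC/C=C/c1ccccc1)C[C@](C)(O)CC(C)OS(=O)(=O)c1ccc(C)cc1
F7 | step 7 | (2S)-2,4-dimethyl-2-[(2R,7E,11E)-2-methyl-12-phenyldodeca-7,11-dien-1-yl]oxetane (C4 epimers) | C[C@H](CCCC/C=C/CC/C=C/c1ccccc1)C[C@@]1(C)CC(C)O1
F8 | step 7 | (4R,6R,11E,15E)-4-hydroperoxy-4,6-dimethyl-16-phenylhexadeca-11,15-dien-2-ol (C2 epimers) | C[C@H](CCCC/C=C/CC/C=C/c1ccccc1)C[C@@](C)(OO)CC(C)O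
F9 | step 9 | methyl (2E,5R,7R,12E,16E)-5-hydroperoxy-3,5,7-trimethyl-17-phenylheptadeca-2,12,16-trienoate | C[C@H](CCCC/C=C/CC/C=C/c1ccccc1)C[C@@](C)(OO)C/C(C)=C/C(=O)OC
F10 | step 6 | [(1E,5E,11R,13E)-14-iodo-11,13-dimethyltetradeca-1,5,13-trien-1-yl]benzene | C[C@H](CCCC/C=C/CC/C=C/c1ccccc1)C/C(C)=C/I
F11 | step 6 | [(1E,5E,11R,13E)-15-ethoxy-11,13-dimethylhexadeca-1,5,13,15-tetraen-1-yl]benzene | C[C@H](CCCC/C=C/CC/C=C/c1ccccc1)C/C(C)=C/C(=C)OCC
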